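**Plan**

- Retrosynthetic cuts, in order: the sulfate O–S bond at C3–O and the two O‑benzyl bonds on ring A; the C2=C3 double bond (back to a dihydroflavonol); the C3–C4 bond of ring C; the O1–C2 ether bond.
- Enabling feature: in ring C the C4 ketone and the oxygen‑bearing C3 form an acyloin unit at the oxidation level of two aldehydes, so C3 and C4 can both start as formyl carbons and be joined by polarity reversal of one of them.
- Forward: ring A (2,4,6‑trihydroxybenzaldehyde, dibenzylated) is joined through O1 to the ring B fragment (methyl 4‑methoxymandelate) by Mitsunobu etherification; reduction and double oxidation give a dialdehyde; ring C closes last by carbene‑catalysed benzoin formation of C3–C4.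
- Dehydrogenation to the flavonol, sulfation of the only free hydroxyl (C3–OH) and hydrogenolysis of the benzyl ethers complete the synthesis.
- Stereochemistry: the target has no stereocentre; C2 (racemic, from the mandelate) and C3 (set in the ring closure) exist only in intermediates and are erased by the dehydrogenation.

Key step: step 6

Remark: the target is drawn as the free hydrogen sulfate; such acids hydrolyse themselves on storage, so the sulfate is carried as its sodium salt and protonated only in the last operation, cold, with immediate lyophilisation.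

**Step 1**
Reactants: 1 2,4,6‑trihydroxybenzaldehyde; 2 benzyl bromide
Product: 3 2,4‑bis(benzyloxy)‑6‑hydroxybenzaldehyde
Conditions: BnBr (2.05 equiv), K2CO3 (2.2 equiv), DMF, 0 °C → rt
Reagents that add atoms: benzyl bromide (compound 2), BrCc1ccccc1
Why: Williamson O‑benzylation under weak base; the 4‑OH and one ortho OH react, while the last ortho OH is held in a hydrogen bond to the formyl oxygen and is the least nucleophilic, so alkylation should stop at the dibenzyl ether when BnBr is limited to two equivalents.

**Step 2**
Reactants: 4 4‑methoxymandelic acid (racemic)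
Product: 5 methyl 4‑methoxymandelate (racemic)
Conditions: MeI, KHCO3, DMF, rt
Reagents that add atoms: iodomethane, CI
Why: SN2 O‑alkylation of the carboxylate; hydrogen carbonate deprotonates only the acid, so the benzylic hydroxyl stays free, and the acid‑labile p‑methoxybenzylic carbinol is spared the acidic methanol of a Fischer esterification.

**Step 3**
Reactants: 3 2,4‑bis(benzyloxy)‑6‑hydroxybenzaldehyde; 5 methyl 4‑methoxymandelate
Product: 6 methyl 2‑[3,5‑bis(benzyloxy)‑2‑formylphenoxy]‑2‑(4‑methoxyphenyl)acetate (racemic)
Conditions: PPh3, DIAD, THF, 0 °C → rt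
Reagents that add atoms: none
Why: Mitsunobu etherification; the salicylaldehyde‑type phenol is acidic enough to protonate the betaine and displaces the oxyphosphonium of the secondary α‑ester carbinol in an SN2 step accelerated by the adjacent ester, the neutral medium avoids the base‑induced aldol closure to a benzofuran that an α‑halo ester alkylation would risk, and the configuration of the new ether carbon is immaterial because 5 is racemic.

**Step 4**
Reactants: 6 methyl 2‑[3,5‑bis(benzyloxy)‑2‑formylphenoxy]‑2‑(4‑methoxyphenyl)acetate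
Product: 7 2‑[3,5‑bis(benzyloxy)‑2‑(hydroxymethyl)phenoxy]‑2‑(4‑methoxyphenyl)ethan‑1‑ol (racemic)
Conditions: LiAlH4, THF, 0 °C; work‑up with H2O and 15% NaOH
Reagents that add atoms: none
Why: hydride reduction of the methyl ester and the aryl aldehyde to the two primary alcohols; aryl and benzyl ethers are inert, and the basic work‑up spares the acid‑sensitive trialkoxybenzyl alcohol.

**Step 5**
Reactants: 7 2‑[3,5‑bis(benzyloxy)‑2‑(hydroxymethyl)phenoxy]‑2‑(4‑methoxyphenyl)ethan‑1‑ol
Product: 8 2,4‑bis(benzyloxy)‑6‑[1‑(4‑methoxyphenyl)‑2‑oxoethoxy]benzaldehyde (racemic)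
Conditions: Dess–Martin periodinane (3 equiv), pyridine, CH2Cl2, 0 °C → rt; taken on without chromatography
Reagents that add atoms: none
Why: Dess–Martin oxidation takes both primary alcohols to aldehydes without strong base or acid, so the enolisable α‑aryl‑α‑aryloxy aldehyde is not exposed to aldol conditions and no over‑oxidation to acids is expected.

**Step 6**
Reactants: 8 2,4‑bis(benzyloxy)‑6‑[1‑(4‑methoxyphenyl)‑2‑oxoethoxy]benzaldehyde
Product: 9 rac‑(2R,3R)‑5,7‑bis(benzyloxy)‑3‑hydroxy‑2‑(4‑methoxyphenyl)chroman‑4‑one (trans)
Conditions: 2‑phenyl‑6,7‑dihydro‑5H‑pyrrolo[2,1‑c][1,2,4]triazol‑2‑ium tetrafluoroborate (15 mol%), Et3N (0.5 equiv), degassed THF, 25 → 40 °C, Ar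
Reagents that add atoms: none
Why: The triazolylidene adds reversibly to the formyl groups, and deprotonation of the ring A adduct gives an aryl‑conjugated enaminol, an acyl anion equivalent at C4, which attacks the strongly electrophilic α‑aryloxy aldehyde carbon C3; proton transfer and loss of the carbene leave the C4 ketone and the C3 carbinol. This is an intramolecular crossed benzoin condensation, whose closest known relatives are the carbene‑catalysed aldehyde–ketone cyclisations of 2‑(2‑oxoalkoxy)benzaldehydes to 3‑hydroxychroman‑4‑ones and the azolium‑catalysed acyloin cyclisation of dialdehydes. Ring C closes in the 6‑exo‑trig mode, the nucleophilic C4 attacking a formyl group whose C=O lies outside the new ring. C3 is the only new stereocentre and is set relative to the racemic C2 by substrate control: the half‑chair transition state places the 2‑aryl group and the forming 3‑hydroxyl both equatorial, and because C3 can epimerise through the enediol under Et3N the trans isomer is also the thermodynamic one (any cis isomer converges in step 7). The step needs chemoselectivity in the choice of donor aldehyde, because an enaminol formed on the aliphatic formyl group could expel the ring A phenoxide; the α‑carbon of that aldehyde bears both an aryl and an aryloxy group, a branching that makes aldehydes slow donors but excellent acceptors, and a triazolium rather than a thiazolium precatalyst is chosen because triazolylidenes as a class prefer aromatic aldehydes as acyl donors. No further control over which carbon becomes the ketone is required, since either acyloin is oxidised to the same flavonol in step 7.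

**Step 7**
Reactants: 9 rac‑(2R,3R)‑5,7‑bis(benzyloxy)‑3‑hydroxy‑2‑(4‑methoxyphenyl)chroman‑4‑one
Product: 10 5,7‑bis(benzyloxy)‑3‑hydroxy‑2‑(4‑methoxyphenyl)‑4H‑chromen‑4‑one (5,7‑di‑O‑benzylkaempferide)
Conditions: I2 (1.1 equiv), KOAc (3 equiv), AcOH, 100 °C
Reagents that add atoms: none
Why: iodine–acetate dehydrogenation of a dihydroflavonol; enolisation toward C3, iodination and loss of HI give the chroman‑3,4‑dione, whose enol tautomer is the flavonol, both stereocentres disappear, and acetate buffers the HI so that the benzyl ethers stay on.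

**Step 8**
Reactants: 10 5,7‑di‑O‑benzylkaempferide
Product: 12 sodium 5,7‑di‑O‑benzylkaempferide 3‑O‑sulfate, via pyridinium 5,7‑di‑O‑benzylkaempferide 3‑O‑sulfate 11 (not isolated)
Conditions: SO3·pyridine (5 equiv), pyridine, 60 °C; then aq. NaHCO3, 0 °C; C18 chromatography
Reagents that add atoms: sulfur trioxide pyridine complex, O=S(=O)([O-])[n+]1ccccc1; sodium hydrogen carbonate, [Na+].OC([O-])=O
Why: O‑sulfonation of the only free hydroxyl (the C3 enol OH) by the amine–SO3 complex; hydrogen carbonate then exchanges pyridinium for sodium, which gives a storable salt and removes a nitrogen base that would slow the hydrogenolysis.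

**Step 9**
Reactants: 12 sodium 5,7‑di‑O‑benzylkaempferide 3‑O‑sulfate
Product: 14 kaempferide 3‑O‑sulfate, via sodium kaempferide 3‑O‑sulfate 13 (not isolated)
Conditions: H2 (1 atm), 10% Pd/C, MeOH–THF, rt; filter; then aq. HCl (1.0 equiv), 0 °C; C18 cartridge (cold dilute HCl wash, MeOH elution), lyophilise
Reagents that add atoms: none
Why: hydrogenolysis of the two aryl benzyl ethers over Pd/C; the sulfate monoester salt, the 4′‑methyl ether and the tetrasubstituted chromone double bond should be untouched at 1 atm, and one equivalent of acid in the cold protonates the sulfate to the acid form.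

**Compound list**

1 | 2,4,6‑trihydroxybenzaldehyde | O=Cc1c(O)cc(O)cc1O | starting material
2 | benzyl bromide | BrCc1ccccc1 | starting material
3 | 2,4‑bis(benzyloxy)‑6‑hydroxybenzaldehyde | O=Cc1c(O)cc(OCc2ccccc2)cc1OCc1ccccc1 | intermediate
4 | 4‑methoxymandelic acid (racemic) | COc1ccc(cc1)C(O)C(O)=O | starting material
5 | methyl 4‑methoxymandelate (racemic) | COc1ccc(cc1)C(O)C(=O)OC | intermediate
6 | methyl 2‑[3,5‑bis(benzyloxy)‑2‑formylphenoxy]‑2‑(4‑methoxyphenyl)acetate (racemic) | COC(=O)C(Oc1cc(OCc2ccccc2)cc(OCc2ccccc2)c1C=O)c1ccc(OC)cc1 | intermediate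
7 | 2‑[3,5‑bis(benzyloxy)‑2‑(hydroxymethyl)phenoxy]‑2‑(4‑methoxyphenyl)ethan‑1‑ol (racemic) | OCC(Oc1cc(OCc2ccccc2)cc(OCc2ccccc2)c1CO)c1ccc(OC)cc1 | intermediate
8 | 2,4‑bis(benzyloxy)‑6‑[1‑(4‑methoxyphenyl)‑2‑oxoethoxy]benzaldehyde (racemic) | COc1ccc(cc1)C(C=O)Oc1cc(OCc2ccccc2)cc(OCc2ccccc2)c1C=O | intermediate
9 | rac‑(2R,3R)‑5,7‑bis(benzyloxy)‑3‑hydroxy‑2‑(4‑methoxyphenyl)chroman‑4‑one (trans, one enantiomer drawn) | COc1ccc(cc1)[C@H]1Oc2cc(OCc3ccccc3)cc(OCc3ccccc3)c2C(=O)[C@@H]1O | intermediate
10 | 5,7‑bis(benzyloxy)‑3‑hydroxy‑2‑(4‑methoxyphenyl)‑4H‑chromen‑4‑one (5,7‑di‑O‑benzylkaempferide) | COc1ccc(cc1)-c1oc2cc(OCc3ccccc3)cc(OCc3ccccc3)c2c(=O)c1O | intermediate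
11 | pyridinium 5,7‑di‑O‑benzylkaempferide 3‑O‑sulfate (not isolated) | COc1ccc(cc1)-c1oc2cc(OCc3ccccc3)cc(OCc3ccccc3)c2c(=O)c1OS(=O)(=O)[O-].c1cc[nH+]cc1 | intermediate
12 | sodium 5,7‑di‑O‑benzylkaempferide 3‑O‑sulfate | COc1ccc(cc1)-c1oc2cc(OCc3ccccc3)cc(OCc3ccccc3)c2c(=O)c1OS(=O)(=O)[O-].[Na+] | intermediate
13 | sodium kaempferide 3‑O‑sulfate (not isolated) | COc1ccc(cc1)-c1oc2cc(O)cc(O)c2c(=O)c1OS(=O)(=O)[O-].[Na+] | intermediate
14 | kaempferide 3‑O‑sulfate | COc1ccc(-c2oc3cc(O)cc(O)c3c(=O)c2OS(=O)(=O)O)cc1 | target

**Step count and risks**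

Total steps: 9. Longest linear sequence: 8 (steps 1, 3, 4, 5, 6, 7, 8, 9); step 2 is a one‑step branch.

Steps most likely to fail:

1. Step 6. The carbene may engage the aliphatic formyl group first. The enaminol formed there can expel the ring A phenoxide (internal redox with acyl transfer) instead of closing the ring, and the enolisable aldehyde can drain into a reversible aldol closure to a five‑membered ring. Closure with the reverse polarity is tolerated, because the iodine step oxidises either acyloin to the same flavonol. Fallback: from dialdehyde 8, the C3–C4 bond is made reductively. SmI2 (2.2 equiv) with t‑BuOH in THF at −78 °C should reduce the more easily reduced aromatic formyl group to its ketyl, which adds to the neighbouring aliphatic aldehyde (pinacol cyclisation) and gives 5,7‑bis(benzyloxy)‑2‑(4‑methoxyphenyl)chromane‑3,4‑diol F1 as a diastereomer mixture. Oxidation of both carbinols with IBX in DMSO, a reagent that does not cleave 1,2‑diols, would give the chroman‑3,4‑dione, whose enol form is 10. The route is rejoined at 10 and step 7 falls away.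

2. Step 5. The first‑formed aliphatic aldehyde can be captured by the still unoxidised benzylic hydroxyl as a seven‑membered lactol and over‑oxidised to a lactone, and the dialdehyde can enolise and self‑condense during isolation. Fallback: from phenol 3, without ever reducing the ring A aldehyde. Methyl (E)‑3‑(4‑methoxyphenyl)prop‑2‑en‑1‑yl carbonate F2 is made from commercial (E)‑4‑methoxycinnamyl alcohol with methyl chloroformate and pyridine. Branched‑selective allylic etherification of 3 with F2 ([Ir(cod)Cl]2, phosphoramidite ligand, THF, rt) should give 2,4‑bis(benzyloxy)‑6‑{[1‑(4‑methoxyphenyl)prop‑2‑en‑1‑yl]oxy}benzaldehyde F3. Lemieux–Johnson cleavage of its vinyl group (OsO4 cat., NaIO4, 2,6‑lutidine, dioxane–H2O) unveils the aliphatic aldehyde in the last operation under near‑neutral conditions. The route is rejoined at 8 and steps 2 to 5 fall away.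

3. Step 8. Sulfonation of the chelated 3‑hydroxyl, flanked by the 2‑aryl group and the C4 carbonyl, may stall, and sulfate or material may be lost while the ionic product is separated from inorganic sulfate. Fallback: from 10, the sulfate is introduced in masked, neutral form. 2,2,2‑Trichloroethyl chlorosulfate with Et3N and DMAP in THF should give 5,7‑bis(benzyloxy)‑2‑(4‑methoxyphenyl)‑4‑oxo‑4H‑chromen‑3‑yl 2,2,2‑trichloroethyl sulfate F4, which can be purified on silica. Reductive fragmentation of the trichloroethyl group with Zn and HCOONH4 in MeOH gives ammonium 5,7‑di‑O‑benzylkaempferide 3‑O‑sulfate F5. Treatment with aq. NaHCO3 and evaporation exchanges ammonium for sodium. The route is rejoined at 12.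

**Further compounds**

F1 | step 6 | 5,7‑bis(benzyloxy)‑2‑(4‑methoxyphenyl)chromane‑3,4‑diol (racemic, diastereomer mixture) | COc1ccc(cc1)C1Oc2cc(OCc3ccccc3)cc(OCc3ccccc3)c2C(O)C1O
F2 | step 5 | methyl (E)‑3‑(4‑methoxyphenyl)prop‑2‑en‑1‑yl carbonate | COC(=O)OC/C=C/c1ccc(OC)cc1
F3 | step 5 | 2,4‑bis(benzyloxy)‑6‑{[1‑(4‑methoxyphenyl)prop‑2‑en‑1‑yl]oxy}benzaldehyde (racemic) | C=CC(Oc1cc(OCc2ccccc2)cc(OCc2ccccc2)c1C=O)c1ccc(OC)cc1
F4 | step 8 | 5,7‑bis(benzyloxy)‑2‑(4‑methoxyphenyl)‑4‑oxo‑4H‑chromen‑3‑yl 2,2,2‑trichloroethyl sulfate | COc1ccc(cc1)-c1oc2cc(OCc3ccccc3)cc(OCc3ccccc3)c2c(=O)c1OS(=O)(=O)OCC(Cl)(Cl)Cl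
F5 | step 8 | ammonium 5,7‑di‑O‑benzylkaempferide 3‑O‑sulfate | COc1ccc(cc1)-c1oc2cc(OCc3ccccc3)cc(OCc3ccccc3)c2c(=O)c1OS(=O)(=O)[O-].[NH4+]
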